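**Retrosynthetic overview**

- Feature: number the ring C1 (quaternary, methyl + homofarnesyl), C2 (CH–CH3), C3, C4, C5 (alkylidene carbon), C6 (CH carrying the hydroxypropyl arm, first carbon Cα). The exocyclic carbon C7 carries a methyl and the formyl carbon C8, and C8 lies cis to C6. An oxygen bridge C8–O–Cα therefore completes a six-membered dihydropyran (O, Cα, C6, C5, C7, C8) over the allyl unit C6–C5=C7.
- Target ⇒ MnO2 oxidation, desilylation and a one-carbon extension (iBu2AlH, Wittig, 9-BBN) ⇒ hydroxy ester 24 ⇒ SmI2 scission of the Cα–O bond ⇒ dihydropyran acid 22.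
- 22 ⇒ boat Ireland–Claisen rearrangement of the 6-cyclohexenyl-6-methyl-1,4-dioxan-2-one 19 (forms C6–Cα, moves the alkene to C5=C7, passes the (R) configuration of C7 on to C6).
- 19 ⇒ diol 16 + bromoacetic acid; 16 ⇒ Sharpless epoxidation and hydride opening of dienol 14 ⇒ Stille coupling of enol triflate 12 with stannane 13.
- 12 ⇒ Me2CuLi addition/triflation of enone 10 ⇒ homofarnesyl Grignard (from farnesyl bromide) + (R)-4-methylcyclohexenone 4 (from (R)-pulegone). Ring order: carbocycle from pulegone, dioxanone closed in step 13, dihydropyran closed in step 14 and opened again in step 16.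

Key step: step 14

Remark: "homofarnesyl" means (3E,7E)-4,8,12-trimethyltrideca-3,7,11-trien-1-yl; stannane 13 is taken as purchasable; the face selectivity of step 10 is assigned by the usual tartrate rule for 2-substituted allylic alcohols.

**Route**

Step 1
Reactants: 1 (R)-(+)-pulegone
Product: 2 (3R)-3-methyl-6-(propan-2-ylidene)cyclohex-1-en-1-yl trifluoromethanesulfonate
Conditions: LiN(iPr)2, THF, −78 °C; PhNTf2, −78 → 0 °C
Reagents that add atoms: N-phenylbis(trifluoromethanesulfonimide), O=S(=O)(N(c1ccccc1)S(=O)(=O)C(F)(F)F)C(F)(F)F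
Why: Kinetic deprotonation at the α'-methylene gives the cross-conjugated lithium dienolate, which is O-sulfonylated (enol triflate formation) without touching the methyl-bearing stereocentre.

Step 2
Reactants: 2 dienyl triflate
Product: 3 (3R)-3-methyl-6-oxocyclohex-1-en-1-yl trifluoromethanesulfonate
Conditions: O3, CH2Cl2/MeOH, −78 °C; Me2S, −78 °C → rt
Reagents that add atoms: ozone, [O-][O+]=O
Why: Ozonolysis should be site-selective for the electron-rich tetrasubstituted isopropylidene alkene over the electron-poor enol triflate alkene.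

Step 3
Reactants: 3 triflyloxy enone
Product: 4 (4R)-4-methylcyclohex-2-en-1-one
Conditions: Pd(OAc)2 (cat.), PPh3, Bu3N, HCO2H, DMF, 60 °C
Reagents that add atoms: none
Why: Palladium-catalysed formate reduction of an enol triflate (oxidative addition, decarboxylation to a palladium hydride, reductive elimination) replaces OTf by H and leaves the γ-stereocentre alone.

Step 4
Reactants: 5 (2E,6E)-farnesyl bromide
Product: 6 phenyl homofarnesyl sulfide
Conditions: PhSCH3, n-BuLi, DABCO, THF, 0 °C; then 5, −78 °C → rt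
Reagents that add atoms: thioanisole, CSc1ccccc1
Why: (Phenylsulfanyl)methyllithium displaces the primary allylic bromide by SN2 (thioanisole-anion alkylation), a one-carbon homologation that leaves the E alkenes unchanged.

Step 5
Reactants: 6 phenyl homofarnesyl sulfide
Product: 7 homofarnesyl iodide
Conditions: MeI (excess), NaI, DMF, 75 °C
Reagents that add atoms: iodomethane, CI; sodium iodide, [Na+].[I-]
Why: S-Methylation gives a sulfonium salt that iodide opens at the primary carbon (Corey–Jautelat sulfide-to-iodide exchange).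

Step 6
Reactants: 7 homofarnesyl iodide; 4 (4R)-4-methylcyclohex-2-en-1-one
Product: 9 trimethyl{[(3S,4R)-4-methyl-3-homofarnesylcyclohex-1-en-1-yl]oxy}silane (3,4-trans), via homofarnesylmagnesium iodide 8 (not isolated)
Conditions: Mg, Et2O, rt → reflux; then 4, CuBr·SMe2 (10 mol%), HMPA, Me3SiCl, THF, −78 °C; Et3N
Reagents that add atoms: chlorotrimethylsilane, C[Si](C)(C)Cl
Why: Copper-catalysed conjugate addition of the Grignard reagent, accelerated by Me3SiCl/HMPA, occurs anti to the C4 methyl and the enolate is trapped as the silyl enol ether that fixes the site of the next dehydrogenation.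

Step 7
Reactants: 9 silyl enol ether
Product: 10 (4R)-4-methyl-3-homofarnesylcyclohex-2-en-1-one
Conditions: Pd(OAc)2 (1.05 equiv), MeCN, rt
Reagents that add atoms: none
Why: Saegusa–Ito oxidation: the palladium enolate can only lose the β-hydrogen at the homofarnesyl-bearing carbon, which restores the enone with the new 3-substituent, and isolated trisubstituted alkenes should not react.

Step 8
Reactants: 10 enone
Product: 12 (3R,4R)-3,4-dimethyl-3-homofarnesylcyclohex-1-en-1-yl trifluoromethanesulfonate, via lithium enolate 11 (not isolated)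
Conditions: Me2CuLi (from MeLi and CuI), Et2O, −20 → 0 °C; then PhNTf2, THF, 0 °C → rt
Reagents that add atoms: lithium dimethylcuprate, [Li+].C[Cu-]C; N-phenylbis(trifluoromethanesulfonimide), O=S(=O)(N(c1ccccc1)S(=O)(=O)C(F)(F)F)C(F)(F)F
Why: Cuprate conjugate addition to the 3,4-disubstituted enone is axial and anti to the pseudoaxial C4 methyl, which sets quaternary C1 with the two methyls trans, and the regiodefined enolate is captured as the enol triflate (McMurry–Scott triflation).

Step 9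
Reactants: 12 enol triflate; 13 2-(tributylstannyl)prop-2-en-1-ol
Product: 14 2-[(3R,4R)-3,4-dimethyl-3-homofarnesylcyclohex-1-en-1-yl]prop-2-en-1-ol
Conditions: Pd(PPh3)4 (10 mol%), LiCl, CuCl, DMSO, 60 °C
Reagents that add atoms: none
Why: Stille cross-coupling under LiCl/CuCl acceleration, the conditions used for hindered 1-substituted vinylstannanes, joins the two sp2 carbons and tolerates the free hydroxyl.

Step 10
Reactants: 14 dienol
Product: 15 {(2R)-2-[(3R,4R)-3,4-dimethyl-3-homofarnesylcyclohex-1-en-1-yl]oxiran-2-yl}methanol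
Conditions: Ti(OiPr)4 (10 mol%), D-(−)-diisopropyl tartrate (12 mol%), t-BuOOH, 4 Å molecular sieves, CH2Cl2, −25 °C
Reagents that add atoms: tert-butyl hydroperoxide, CC(C)(C)OO
Why: Katsuki–Sharpless asymmetric epoxidation is hydroxyl-directed, so only the allylic 1,1-disubstituted alkene reacts, and D-(−)-tartrate delivers oxygen to the face that gives (R) at C7 (the sense that gives (R)-2-methylglycidol from methallyl alcohol).

Step 11
Reactants: 15 epoxy alcohol
Product: 16 (2R)-2-[(3R,4R)-3,4-dimethyl-3-homofarnesylcyclohex-1-en-1-yl]propane-1,2-diol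
Conditions: LiAlH4, THF, 0 °C
Reagents that add atoms: none
Why: Hydride opens the epoxide by SN2 at its unhindered primary carbon (regioselective epoxide reduction), which becomes the C7 methyl while the C7–O bond and its configuration stay.

Step 12
Reactants: 16 diol; 17 bromoacetic acid
Product: 18 {[(2R)-2-hydroxy-2-[(3R,4R)-3,4-dimethyl-3-homofarnesylcyclohex-1-en-1-yl]propyl]oxy}acetic acid
Conditions: NaH (3 equiv), THF, 0 → 60 °C; aq. NaH2PO4 work-up
Reagents that add atoms: none
Why: Williamson etherification with sodium bromoacetate should alkylate only the primary alkoxide, the tertiary one being too hindered.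

Step 13
Reactants: 18 hydroxy acid
Product: 19 (6R)-6-methyl-6-[(3R,4R)-3,4-dimethyl-3-homofarnesylcyclohex-1-en-1-yl]-1,4-dioxan-2-one
Conditions: EDC·HCl, DMAP, CH2Cl2 (0.01 M), 0 °C → rt
Reagents that add atoms: none
Why: Carbodiimide/DMAP activation (Steglich lactonisation) closes the six-membered lactone onto the tertiary hydroxyl under neutral conditions that spare the tertiary allylic C–O bond and the polyene.

Step 14
Reactants: 19 dioxanone
Product: 22 (1R,7R,8R,8aS)-4,7,8-trimethyl-8-homofarnesyl-3,5,6,7,8,8a-hexahydro-1H-isochromene-1-carboxylic acid, via silyl ketene acetal 20 (not isolated), via trimethylsilyl ester 21 (not isolated)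
Conditions: LiN(SiMe3)2, Me3SiCl/Et3N (premixed), THF, −78 °C → rt; then toluene, 80 °C; aq. NaH2PO4 work-up
Reagents that add atoms: none
Why: Enolisation with Me3SiCl present gives the endocyclic silyl ketene acetal 20, which should undergo a concerted [3,3] sigmatropic shift in which the C7–O(acyl) bond breaks, C6–Cα forms and the alkene moves to C5=C7. The closest known reaction type is the Ireland–Claisen rearrangement of 6-alkenyl-1,4-dioxan-2-ones to dihydropyran-2-carboxylic acids. The dihydropyran (O, Cα, C6, C5, C7, C8) closes through the sigmatropic C6–Cα bond formation itself, in a boat, bicyclo[2.2.2]octane-like array where the O–C8H2 tether spans termini 1 and 4 of the hexadiene, while the lactone ring opens. C6 is set by suprafacial 1,3-transfer from (R)-C7: the tether forces C8 syn to C6, so the acyl oxygen sits on the C6 face syn to the C1 methyl and Cα is delivered there; the configuration at Cα (its H cis to H-6) follows from the ring-locked ketene acetal and the boat, and is erased in step 16. The step needs the pericyclic path to beat heterolysis and elimination of the tertiary allylic ester and needs Cα to reach C6 next to quaternary C1; silylation in situ at −78 °C, a non-acidic medium and a half-chair with the homofarnesyl group pseudoaxial on the opposite face should secure this.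

Step 15
Reactants: 22 acid
Product: 23 methyl (1R,7R,8R,8aS)-4,7,8-trimethyl-8-homofarnesyl-3,5,6,7,8,8a-hexahydro-1H-isochromene-1-carboxylate
Conditions: MeI, K2CO3, DMF, rt
Reagents that add atoms: iodomethane, CI
Why: SN2 O-alkylation of the potassium carboxylate gives the methyl ester needed for ketyl formation in the next step.

Step 16
Reactants: 23 methyl ester
Product: 24 methyl 2-[(1S,2R,3R,6Z)-6-(1-hydroxypropan-2-ylidene)-2,3-dimethyl-2-homofarnesylcyclohexyl]acetate
Conditions: SmI2 (3 equiv), HMPA, MeOH, THF, −78 → 0 °C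
Reagents that add atoms: none
Why: Electron transfer from SmI2 to the ester gives a ketyl that expels the α-alkoxide (reductive cleavage of an α-alkoxy ester), and protonation of the samarium enolate leaves the CH2CO2Me arm on C6 and the free allylic alcohol with the Z geometry imposed by the former ring.

Step 17
Reactants: 24 hydroxy ester
Product: 25 methyl 2-[(1S,2R,3R,6Z)-6-{1-[(tert-butyldimethylsilyl)oxy]propan-2-ylidene}-2,3-dimethyl-2-homofarnesylcyclohexyl]acetate
Conditions: TBSCl, imidazole, DMF, rt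
Reagents that add atoms: tert-butyl(chloro)dimethylsilane, CC(C)(C)[Si](C)(C)Cl
Why: Standard silyl protection masks the allylic alcohol against the hydride, ylide and borane steps that follow.

Step 18
Reactants: 25 silyl ether ester
Product: 26 2-[(1S,2R,3R,6Z)-6-{1-[(tert-butyldimethylsilyl)oxy]propan-2-ylidene}-2,3-dimethyl-2-homofarnesylcyclohexyl]acetaldehyde
Conditions: iBu2AlH (1.1 equiv), CH2Cl2, −78 °C; aq. potassium sodium tartrate
Reagents that add atoms: none
Why: Partial ester reduction stops at the tetrahedral aluminium hemiacetal at −78 °C and gives the aldehyde on work-up; C6 is β to the carbonyl and cannot epimerise.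

Step 19
Reactants: 26 aldehyde
Product: 27 tert-butyl{[(2Z)-2-[(2S,3R,4R)-3,4-dimethyl-2-(prop-2-en-1-yl)-3-homofarnesylcyclohexylidene]propyl]oxy}dimethylsilane
Conditions: Ph3PCH3Br, KOtBu, THF, 0 °C → rt
Reagents that add atoms: methyltriphenylphosphonium bromide, C[P+](c1ccccc1)(c1ccccc1)c1ccccc1.[Br-]
Why: Wittig methylenation of the unhindered aldehyde adds the third side-chain carbon as a terminal alkene.

Step 20
Reactants: 27 terminal alkene
Product: 29 3-[(1S,2R,3R,6Z)-6-{1-[(tert-butyldimethylsilyl)oxy]propan-2-ylidene}-2,3-dimethyl-2-homofarnesylcyclohexyl]propan-1-ol, via B-alkyl-9-BBN adduct 28 (not isolated)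
Conditions: 9-BBN, THF, 0 °C → rt; then NaOH, H2O2, H2O, 0 °C → rt
Reagents that add atoms: hydrogen peroxide, OO
Why: Brown hydroboration–oxidation with 9-BBN is anti-Markovnikov and far faster at the monosubstituted alkene than at the tri- and tetrasubstituted ones, so only the terminal alkene should become the primary alcohol.

Step 21
Reactants: 29 silyl ether alcohol
Product: 30 (2Z)-2-[(2S,3R,4R)-2-(3-hydroxypropyl)-3,4-dimethyl-3-homofarnesylcyclohexylidene]propan-1-ol
Conditions: Bu4NF, THF, rt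
Reagents that add atoms: none
Why: Fluoride cleaves the Si–O bond (silyl ether deprotection) and nothing else in the molecule.

Step 22
Reactants: 30 diol
Product: 31 (2Z)-2-[(2S,3R,4R)-2-(3-hydroxypropyl)-3,4-dimethyl-3-homofarnesylcyclohexylidene]propanal (target, CNP0167080.1)
Conditions: MnO2 (activated, excess), CH2Cl2, rt
Reagents that add atoms: none
Why: MnO2 oxidises only the allylic primary alcohol (chemoselective allylic oxidation), giving the enal with the geometry fixed in step 14 while the saturated primary alcohol remains.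

**Compound list**

1 | (R)-(+)-pulegone | C[C@@H]1CCC(=C(C)C)C(=O)C1 | starting material
2 | (3R)-3-methyl-6-(propan-2-ylidene)cyclohex-1-en-1-yl trifluoromethanesulfonate | C[C@@H]1CCC(=C(C)C)C(OS(=O)(=O)C(F)(F)F)=C1 | intermediate
3 | (3R)-3-methyl-6-oxocyclohex-1-en-1-yl trifluoromethanesulfonate | C[C@@H]1CCC(=O)C(OS(=O)(=O)C(F)(F)F)=C1 | intermediate
4 | (4R)-4-methylcyclohex-2-en-1-one | C[C@@H]1CCC(=O)C=C1 | intermediate
5 | (2E,6E)-farnesyl bromide | CC(C)=CCC/C(C)=C/CC/C(C)=C/CBr | starting material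
6 | phenyl homofarnesyl sulfide | CC(C)=CCC/C(C)=C/CC/C(C)=C/CCSc1ccccc1 | intermediate
7 | homofarnesyl iodide | CC(C)=CCC/C(C)=C/CC/C(C)=C/CCI | intermediate
8 | homofarnesylmagnesium iodide | CC(C)=CCC/C(C)=C/CC/C(C)=C/CC[Mg]I | intermediate
9 | trimethyl{[(3S,4R)-4-methyl-3-homofarnesylcyclohex-1-en-1-yl]oxy}silane | CC(C)=CCC/C(C)=C/CC/C(C)=C/CC[C@H]1[C@H](C)CCC(O[Si](C)(C)C)=C1 | intermediate
10 | (4R)-4-methyl-3-homofarnesylcyclohex-2-en-1-one | CC(C)=CCC/C(C)=C/CC/C(C)=C/CCC1=CC(=O)CC[C@H]1C | intermediate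
11 | lithium (3R,4R)-3,4-dimethyl-3-homofarnesylcyclohex-1-en-1-olate | CC(C)=CCC/C(C)=C/CC/C(C)=C/CC[C@]1(C)[C@H](C)CCC([O-])=C1.[Li+] | intermediate
12 | (3R,4R)-3,4-dimethyl-3-homofarnesylcyclohex-1-en-1-yl trifluoromethanesulfonate | CC(C)=CCC/C(C)=C/CC/C(C)=C/CC[C@]1(C)[C@H](C)CCC(OS(=O)(=O)C(F)(F)F)=C1 | intermediate
13 | 2-(tributylstannyl)prop-2-en-1-ol | C=C(CO)[Sn](CCCC)(CCCC)CCCC | starting material
14 | 2-[(3R,4R)-3,4-dimethyl-3-homofarnesylcyclohex-1-en-1-yl]prop-2-en-1-ol | CC(C)=CCC/C(C)=C/CC/C(C)=C/CC[C@]1(C)[C@H](C)CCC(C(=C)CO)=C1 | intermediate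
15 | {(2R)-2-[(3R,4R)-3,4-dimethyl-3-homofarnesylcyclohex-1-en-1-yl]oxiran-2-yl}methanol | CC(C)=CCC/C(C)=C/CC/C(C)=C/CC[C@]1(C)[C@H](C)CCC([C@]2(CO2)CO)=C1 | intermediate
16 | (2R)-2-[(3R,4R)-3,4-dimethyl-3-homofarnesylcyclohex-1-en-1-yl]propane-1,2-diol | CC(C)=CCC/C(C)=C/CC/C(C)=C/CC[C@]1(C)[C@H](C)CCC([C@](O)(C)CO)=C1 | intermediate
17 | bromoacetic acid | OC(=O)CBr | starting material
18 | {[(2R)-2-hydroxy-2-[(3R,4R)-3,4-dimethyl-3-homofarnesylcyclohex-1-en-1-yl]propyl]oxy}acetic acid | CC(C)=CCC/C(C)=C/CC/C(C)=C/CC[C@]1(C)[C@H](C)CCC([C@](O)(C)COCC(=O)O)=C1 | intermediate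
19 | (6R)-6-methyl-6-[(3R,4R)-3,4-dimethyl-3-homofarnesylcyclohex-1-en-1-yl]-1,4-dioxan-2-one | CC(C)=CCC/C(C)=C/CC/C(C)=C/CC[C@]1(C)[C@H](C)CCC(=C1)[C@]2(C)COCC(=O)O2 | intermediate
20 | {[(6R)-6-methyl-6-[(3R,4R)-3,4-dimethyl-3-homofarnesylcyclohex-1-en-1-yl]-5,6-dihydro-1,4-dioxin-2-yl]oxy}trimethylsilane | CC(C)=CCC/C(C)=C/CC/C(C)=C/CC[C@]1(C)[C@H](C)CCC(=C1)[C@]2(C)COC=C(O[Si](C)(C)C)O2 | intermediate
21 | trimethylsilyl (1R,7R,8R,8aS)-4,7,8-trimethyl-8-homofarnesyl-3,5,6,7,8,8a-hexahydro-1H-isochromene-1-carboxylate | CC(C)=CCC/C(C)=C/CC/C(C)=C/CC[C@]1(C)[C@H](C)CCC2=C(C)CO[C@@H](C(=O)O[Si](C)(C)C)[C@@H]12 | intermediate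
22 | (1R,7R,8R,8aS)-4,7,8-trimethyl-8-homofarnesyl-3,5,6,7,8,8a-hexahydro-1H-isochromene-1-carboxylic acid | CC(C)=CCC/C(C)=C/CC/C(C)=C/CC[C@]1(C)[C@H](C)CCC2=C(C)CO[C@@H](C(=O)O)[C@@H]12 | intermediate
23 | methyl (1R,7R,8R,8aS)-4,7,8-trimethyl-8-homofarnesyl-3,5,6,7,8,8a-hexahydro-1H-isochromene-1-carboxylate | CC(C)=CCC/C(C)=C/CC/C(C)=C/CC[C@]1(C)[C@H](C)CCC2=C(C)CO[C@@H](C(=O)OC)[C@@H]12 | intermediate
24 | methyl 2-[(1S,2R,3R,6Z)-6-(1-hydroxypropan-2-ylidene)-2,3-dimethyl-2-homofarnesylcyclohexyl]acetate | CC(C)=CCC/C(C)=C/CC/C(C)=C/CC[C@]1(C)[C@H](C)CC/C(=C(\C)CO)[C@H]1CC(=O)OC | intermediate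
25 | methyl 2-[(1S,2R,3R,6Z)-6-{1-[(tert-butyldimethylsilyl)oxy]propan-2-ylidene}-2,3-dimethyl-2-homofarnesylcyclohexyl]acetate | CC(C)=CCC/C(C)=C/CC/C(C)=C/CC[C@]1(C)[C@H](C)CC/C(=C(\C)CO[Si](C)(C)C(C)(C)C)[C@H]1CC(=O)OC | intermediate
26 | 2-[(1S,2R,3R,6Z)-6-{1-[(tert-butyldimethylsilyl)oxy]propan-2-ylidene}-2,3-dimethyl-2-homofarnesylcyclohexyl]acetaldehyde | CC(C)=CCC/C(C)=C/CC/C(C)=C/CC[C@]1(C)[C@H](C)CC/C(=C(\C)CO[Si](C)(C)C(C)(C)C)[C@H]1CC=O | intermediate
27 | tert-butyl{[(2Z)-2-[(2S,3R,4R)-3,4-dimethyl-2-(prop-2-en-1-yl)-3-homofarnesylcyclohexylidene]propyl]oxy}dimethylsilane | CC(C)=CCC/C(C)=C/CC/C(C)=C/CC[C@]1(C)[C@H](C)CC/C(=C(\C)CO[Si](C)(C)C(C)(C)C)[C@H]1CC=C | intermediate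
28 | B-alkyl-9-borabicyclo[3.3.1]nonane adduct of 27 (boron on the terminal carbon) | CC(C)=CCC/C(C)=C/CC/C(C)=C/CC[C@]1(C)[C@H](C)CC/C(=C(\C)CO[Si](C)(C)C(C)(C)C)[C@H]1CCCB2C3CCCC2CCC3 | intermediate
29 | 3-[(1S,2R,3R,6Z)-6-{1-[(tert-butyldimethylsilyl)oxy]propan-2-ylidene}-2,3-dimethyl-2-homofarnesylcyclohexyl]propan-1-ol | CC(C)=CCC/C(C)=C/CC/C(C)=C/CC[C@]1(C)[C@H](C)CC/C(=C(\C)CO[Si](C)(C)C(C)(C)C)[C@H]1CCCO | intermediate
30 | (2Z)-2-[(2S,3R,4R)-2-(3-hydroxypropyl)-3,4-dimethyl-3-homofarnesylcyclohexylidene]propan-1-ol | CC(C)=CCC/C(C)=C/CC/C(C)=C/CC[C@]1(C)[C@H](C)CC/C(=C(\C)CO)[C@H]1CCCO | intermediate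
31 | (2Z)-2-[(2S,3R,4R)-2-(3-hydroxypropyl)-3,4-dimethyl-3-homofarnesylcyclohexylidene]propanal | CC(C)=CCC/C(C)=C/CC/C(C)=C/CC[C@]1(C)[C@H](C)CC/C(=C(\C)C=O)[C@H]1CCCO | target

**Step count and risks**

Total step count: 22. Longest linear sequence: 20 steps (steps 1–3 and 6–22, from (R)-pulegone).

Steps most likely to fail:

1. Step 14. The boat may be too crowded, with the silyloxy-bearing carbon eclipsing C4H2 and Cα approaching C6 beside quaternary C1. Heterolysis of the tertiary allylic C7–O bond followed by elimination could then overtake the concerted shift, or the ketene acetal could survive heating and decompose. The fallback sets out from 16 and comes back to the route at 25. The primary hydroxyl of 16 is silylated (TBSCl, imidazole, CH2Cl2, 0 °C) to give (2R)-1-[(tert-butyldimethylsilyl)oxy]-2-[(3R,4R)-3,4-dimethyl-3-homofarnesylcyclohex-1-en-1-yl]propan-2-ol F1. F1 is then heated with trimethyl orthoacetate and catalytic propionic acid (xylene, 140 °C; Johnson orthoester Claisen rearrangement), which should give 25 directly. In this open-chain variant the alkene geometry rests on the chair placing the CH2OSi group pseudoaxial (to avoid A(1,2) strain against C4H2) and is no longer enforced by a ring, so the E isomer with inverted C6 may have to be separated.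

2. Step 10. The tertiary allylic epoxide may be opened or rearranged by the titanium Lewis acid during reaction or work-up, and reagent control of the face may be incomplete on this 2-dienyl allylic alcohol. The fallback sets out from 12 and comes back at 16.
   - Triflate 12 is stannylated (Me3SnSnMe3, Pd(PPh3)4, LiCl, THF, 60 °C) to trimethyl[(3R,4R)-3,4-dimethyl-3-homofarnesylcyclohex-1-en-1-yl]stannane F2.
   - Tin–lithium exchange (MeLi, THF, −78 °C) gives (3R,4R)-3,4-dimethyl-3-homofarnesylcyclohex-1-en-1-yllithium F3, and MgBr2·OEt2 converts it into the alkenylmagnesium bromide F4.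
   - F4 is added at −78 °C to (1S,2R,5S)-8-phenylmenthyl pyruvate F5, made from commercial (+)-8-phenylmenthol and pyruvoyl chloride (pyridine, CH2Cl2). Auxiliary-controlled addition to the chelated α-keto ester (Whitesell) should give (1S,2R,5S)-8-phenylmenthyl (2R)-2-hydroxy-2-[(3R,4R)-3,4-dimethyl-3-homofarnesylcyclohex-1-en-1-yl]propanoate F6.
   - LiAlH4 (THF, 0 °C) reduces F6 to 16 and returns the auxiliary alcohol.

3. Step 9. Transmetalation from the α-substituted vinylstannane to palladium may be slow, so that protodestannylation, homocoupling or cine substitution competes. The fallback sets out from 12 and comes back at 14. Miyaura borylation of 12 (B2pin2, PdCl2(dppf), KOAc, dioxane, 80 °C) gives 2-[(3R,4R)-3,4-dimethyl-3-homofarnesylcyclohex-1-en-1-yl]-4,4,5,5-tetramethyl-1,3,2-dioxaborolane F7. Suzuki–Miyaura coupling of F7 with commercial 2-bromoprop-2-en-1-ol (Pd(PPh3)4, aq. K3PO4, THF, 60 °C) should give 14.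

Further compounds

F1 | step 14 | (2R)-1-[(tert-butyldimethylsilyl)oxy]-2-[(3R,4R)-3,4-dimethyl-3-homofarnesylcyclohex-1-en-1-yl]propan-2-ol | CC(C)=CCC/C(C)=C/CC/C(C)=C/CC[C@]1(C)[C@H](C)CCC([C@](O)(C)CO[Si](C)(C)C(C)(C)C)=C1
F2 | step 10 | trimethyl[(3R,4R)-3,4-dimethyl-3-homofarnesylcyclohex-1-en-1-yl]stannane | CC(C)=CCC/C(C)=C/CC/C(C)=C/CC[C@]1(C)[C@H](C)CCC([Sn](C)(C)C)=C1
F3 | step 10 | (3R,4R)-3,4-dimethyl-3-homofarnesylcyclohex-1-en-1-yllithium | CC(C)=CCC/C(C)=C/CC/C(C)=C/CC[C@]1(C)[C@H](C)CCC([Li])=C1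
F4 | step 10 | (3R,4R)-3,4-dimethyl-3-homofarnesylcyclohex-1-en-1-ylmagnesium bromide | CC(C)=CCC/C(C)=C/CC/C(C)=C/CC[C@]1(C)[C@H](C)CCC([Mg]Br)=C1
F5 | step 10 | (1S,2R,5S)-5-methyl-2-(2-phenylpropan-2-yl)cyclohexyl 2-oxopropanoate | CC(=O)C(=O)O[C@H]1C[C@@H](C)CC[C@@H]1C(C)(C)c1ccccc1
F6 | step 10 | (1S,2R,5S)-5-methyl-2-(2-phenylpropan-2-yl)cyclohexyl (2R)-2-hydroxy-2-[(3R,4R)-3,4-dimethyl-3-homofarnesylcyclohex-1-en-1-yl]propanoate | CC(C)=CCC/C(C)=C/CC/C(C)=C/CC[C@]1(C)[C@H](C)CCC([C@](O)(C)C(=O)O[C@H]2C[C@@H](C)CC[C@@H]2C(C)(C)c3ccccc3)=C1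
F7 | step 9 | 2-[(3R,4R)-3,4-dimethyl-3-homofarnesylcyclohex-1-en-1-yl]-4,4,5,5-tetramethyl-1,3,2-dioxaborolane | CC(C)=CCC/C(C)=C/CC/C(C)=C/CC[C@]1(C)[C@H](C)CCC(B2OC(C)(C)C(C)(C)O2)=C1
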